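**Plan**
- Retrosynthesis cuts the C3–O and C4–O bonds of both halves (back to a 6,6′-linked bis-flav-3-ene), then C3=C4 (metathesis) and O1–C2 (allylic etherification) of both pyran rings, and last the C6–C6′ biaryl bond (phenol coupling of a monocyclic benzaldehyde).
- Forward: the biaryl is made first by oxidative dimerisation; both O1–C2 bonds and both C rings are then made two-directionally; the two diols are installed one half at a time.
- Stereochemistry: C2 of both halves comes from one iridium/phosphoramidite catalyst; C3 and C4 are relayed from C2 by anti iodo-acyloxylation and acyloxy participation. Dry conditions (Prévost) give the 3,4-trans half, wet conditions (Woodward) the all-cis half.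
- Enabling feature: O7 of each half is para to C4a, so its substituent sets the nucleophilicity of that half's C3=C4 bond and the lability of its C4. O7(A) and O7(B) are also the two OH groups of a 2,2′-biphenol flanking C6–C6′, so one can be tosylated and the other benzylated; the benzyl-ether half reacts first.

Key step: step 11

Remark 1: the C6–C6′ axis has only two ortho substituents and is taken as freely rotating; flavan numbering is used with suffix A for the (2R,3R,4R) all-cis half and B for the (2R,3R,4S) half, and α means the face of a pyran ring that carries its C2 aryl group (the SMILES carry the absolute configuration).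
Remark 2: the enantiomer of the phosphoramidite ligand in step 9 is assigned by analogy with cinnamyl carbonate/phenoxide pairs; the one meant is that which gives the S ethers of 11.

**Route**

Step 1
Reactants: 1 2,3,4-trihydroxybenzaldehyde
Product: 2 3-(benzyloxy)-2,4-dihydroxybenzaldehyde
Conditions: NaH (3.1 equiv), DMSO–THF, 0 °C→rt; BnBr (1.0 equiv), rt; aq HCl
Reagents that add atoms: benzyl bromide BrCc1ccccc1
Why: Williamson etherification of the trianion, in which the 2- and 4-oxides are delocalised into the formyl group and the 3-oxide is the most nucleophilic (the logic that alkylates O3 of the 3,4-dihydroxybenzaldehyde dianion); no stereocentre.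

Step 2
Reactants: 2 3-(benzyloxy)-2,4-dihydroxybenzaldehyde (two molecules)
Product: 3 5,5′-bis(benzyloxy)-4,4′,6,6′-tetrahydroxybiphenyl-3,3′-dicarbaldehyde
Conditions: Na2S2O8 (0.55 equiv), FeSO4·7H2O (5 mol %), acetone–H2O, 50 °C
Reagents that add atoms: none
Why: Oxidative phenol coupling of the dehydrodivanillin type; C5 is the only free position ortho/para to the phenoxyl oxygens (ortho to O4, para to O2), C3 is blocked by the benzyl ether, and the product has no such position left.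

Step 3
Reactants: 3 5,5′-bis(benzyloxy)-4,4′,6,6′-tetrahydroxybiphenyl-3,3′-dicarbaldehyde
Product: 4 5,5′-bis(benzyloxy)-4,4′,6′-trihydroxy-6-(tosyloxy)biphenyl-3,3′-dicarbaldehyde
Conditions: TsCl (1.0 equiv), Et3N (1.0 equiv), CH2Cl2, −20→0 °C
Reagents that add atoms: 4-toluenesulfonyl chloride Cc1ccc(S(=O)(=O)Cl)cc1
Why: Mono-sulfonylation of a 2,2′-biphenol: the 6/6′-OH groups (para to CHO, not chelated) are far more acidic than the formyl-chelated 4/4′-OH, the first ionisation is favoured by the O–H···O− bridge across the axis, and the first tosyl group shields its neighbour.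

Step 4
Reactants: 4 5,5′-bis(benzyloxy)-4,4′,6′-trihydroxy-6-(tosyloxy)biphenyl-3,3′-dicarbaldehyde
Product: 5 5,5′,6′-tris(benzyloxy)-4,4′-dihydroxy-6-(tosyloxy)biphenyl-3,3′-dicarbaldehyde
Conditions: BnBr (1.1 equiv), KHCO3 (1.5 equiv), DMF, 40 °C
Reagents that add atoms: benzyl bromide BrCc1ccccc1
Why: Chemoselective Williamson etherification; hydrogen carbonate ionises only the para-formyl 6′-OH while the two chelated ortho-formyl OH groups stay protonated (as in 4-O-alkylation of 2,4-dihydroxybenzaldehyde).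

Step 5
Reactants: 5 5,5′,6′-tris(benzyloxy)-4,4′-dihydroxy-6-(tosyloxy)biphenyl-3,3′-dicarbaldehyde
Product: 6 5,5′,6′-tris(benzyloxy)-4,4′-dihydroxy-6-(tosyloxy)-3,3′-divinylbiphenyl
Conditions: MePPh3Br (2.5 equiv), NaHMDS (4.6 equiv), THF, 0 °C→rt; aq NH4Cl
Reagents that add atoms: methyltriphenylphosphonium bromide C[P+](c1ccccc1)(c1ccccc1)c1ccccc1.[Br-]
Why: Two-fold Wittig methylenation of the salicylaldehyde phenoxides; the aryl tosylate and benzyl ethers are inert to the ylide.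

Step 6
Reactants: 7 4-(benzyloxy)benzaldehyde
Product: 8 ethyl (E)-3-[4-(benzyloxy)phenyl]prop-2-enoate
Conditions: (EtO)2P(O)CH2CO2Et, NaH, THF, 0 °C→rt
Reagents that add atoms: triethyl phosphonoacetate CCOC(=O)CP(=O)(OCC)OCC
Why: Horner–Wadsworth–Emmons olefination, E-selective for aryl aldehydes.

Step 7
Reactants: 8 ethyl (E)-3-[4-(benzyloxy)phenyl]prop-2-enoate
Product: 9 (E)-3-[4-(benzyloxy)phenyl]prop-2-en-1-ol
Conditions: DIBAL-H (2.2 equiv), CH2Cl2, −78 °C; Rochelle salt
Reagents that add atoms: none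
Why: 1,2-Reduction of the enoate to the allylic alcohol without touching the double bond or the benzyl ether.

Step 8
Reactants: 9 (E)-3-[4-(benzyloxy)phenyl]prop-2-en-1-ol
Product: 10 (E)-3-[4-(benzyloxy)phenyl]allyl methyl carbonate
Conditions: ClCO2Me, pyridine, CH2Cl2, 0 °C
Reagents that add atoms: methyl chloroformate COC(=O)Cl
Why: O-Acylation gives the carbonate leaving group needed for iridium allyl formation.

Step 9
Reactants: 6 5,5′,6′-tris(benzyloxy)-4,4′-dihydroxy-6-(tosyloxy)-3,3′-divinylbiphenyl; 10 (E)-3-[4-(benzyloxy)phenyl]allyl methyl carbonate (2.4 equiv)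
Product: 11 4,4′-bis{[(1S)-1-(4-benzyloxyphenyl)prop-2-en-1-yl]oxy}-5,5′,6′-tris(benzyloxy)-6-(tosyloxy)-3,3′-divinylbiphenyl
Conditions: 6, LiHMDS (2.0 equiv), THF, 0 °C; then 10, [Ir(cod)Cl]2 (4 mol %), (Sa,S,S)-(1,1′-binaphthalene-2,2′-diyl) N,N-bis(1-phenylethyl)phosphoramidite (8 mol %, pre-activated with n-PrNH2), THF, rt→50 °C, dark
Reagents that add atoms: none
Why: Two-fold iridium-catalysed enantioselective allylic etherification, in which each phenoxide attacks the aryl-substituted terminus of the π-allyl iridium complex under catalyst control to set C2(A) and C2(B) as S ethers; two independent events should leave most of the minor enantiomer as a separable diastereomer.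

Step 10
Reactants: 11 4,4′-bis{[(1S)-1-(4-benzyloxyphenyl)prop-2-en-1-yl]oxy}-5,5′,6′-tris(benzyloxy)-6-(tosyloxy)-3,3′-divinylbiphenyl
Product: 12 (2S,2′S)-6,6′-bi(2H-chromene), each ring 2-(4-benzyloxyphenyl) and 8-OBn, unit A 7-OTs, unit B 7-OBn
Conditions: [RuCl2(H2IMes)(PCy3)(=CHPh)] (10 mol %), 1,4-benzoquinone (10 mol %), CH2Cl2, 40 °C, dark
Reagents that add atoms: none
Why: Two ring-closing metatheses, each joining the styrene CH= and the allyl CH= in a six-membered ring with loss of ethene; C2 is not touched, benzoquinone suppresses Ru–H olefin migration and light is excluded because 2H-chromenes ring-open photochemically.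

Step 11
Reactants: 12 (2S,2′S)-6,6′-bi(2H-chromene), unit A 7-OTs, unit B 7-OBn
Product: 15 unit-B 3α,4β-dibenzoate (2,3-cis-3,4-trans flavan) joined at C6 to the unchanged unit-A flav-3-ene, via trans-iodo benzoate 13 (not isolated), via dioxolanylium benzoate 14 (not isolated)
Conditions: I2 (1.0 equiv), AgOBz (2.2 equiv), dry benzene, rt, dark; then 70–80 °C
Reagents that add atoms: silver benzoate [Ag+].[O-]C(=O)c1ccccc1
Why: Prévost trans-diacyloxylation run on one of two chromene double bonds: benzoyl hypoiodite delivers I+ to C3(B) on the β face, anti to the C2(B) aryl group, and benzoate to the benzylic C4(B) on the α face, giving 13. Silver then removes the iodide while the C4 benzoate carbonyl oxygen attacks C3(B) from the α face (5-exo-tet closure of the transient 2-phenyl-1,3-dioxolan-2-ylium ring of 14; no ring of the product is closed), and a second benzoate opens this ion at the benzylic C4(B) from the β face. C3(B) thus ends with an α oxygen by single inversion and C4(B) with a β oxygen by single inversion, both relayed from C2(B), which is the 2,3-cis-3,4-trans array of unit B; a C4(B) cation, if it forms, is also captured on the β face, so both pathways converge. The step needs site selectivity between two otherwise identical styrene-type C3=C4 bonds: that of unit B is para to the donor O7(B) benzyl ether and that of unit A para to the acceptor O7(A) tosylate, and electrophilic additions to styrenes respond steeply to such para substituents, so one equivalent of iodine should be consumed by unit B alone. The closest known reactions are the Prévost reaction of cyclic styrenes and 2H-chromenes and the preference of electrophilic halogen for the more electron-rich of two alkenes.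

Step 12
Reactants: 15 unit-B 3α,4β-dibenzoate joined to the unit-A flav-3-ene
Product: 19 unit-A 3α,4α-diacetate (all-cis) and unit-B 3α,4β-dibenzoate, via trans-iodo acetate 16 (not isolated), via dioxolanylium acetate 17 (not isolated), via cis-hydroxy acetate 18 (not isolated)
Conditions: I2 (1.1 equiv), AgOAc (2.3 equiv), AcOH, rt (addition complete before heating); AcOH–H2O (1.5 equiv H2O), 60 °C; crude: Ac2O, pyridine, DMAP, rt
Reagents that add atoms: silver acetate CC(=O)[O-].[Ag+]; water O; acetic anhydride CC(=O)OC(C)=O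
Why: Woodward cis-hydroxylation: acetyl hypoiodite adds I to C3(A) anti to the C2(A) aryl group and acetate to C4(A), silver-assisted acetoxy participation gives the α-fused 2-methyl-1,3-dioxolan-2-ylium ion 17, and water adds to its cationic carbon so that both oxygens stay on the α face (all-cis unit A), helped by the para tosylate which disfavours opening to a C4(A) cation; acetylation merges the hydroxy-acetate regioisomers into one diacetate.

Step 13
Reactants: 19 unit-A 3α,4α-diacetate and unit-B 3α,4β-dibenzoate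
Product: 21 7(A)-phenol pentabenzyl ether of the target, via tetraol tosylate 20 (not isolated)
Conditions: NaOMe (0.5 equiv), MeOH–THF, rt; then Mg turnings (10 equiv), rt; aq NH4Cl
Reagents that add atoms: none
Why: Zemplén transesterification removes the four esters while O7(A) is still sulfonylated (so no para-quinone methide can expel a C4 acetate), then single-electron reduction by Mg/MeOH cleaves the aryl tosylate S–O bond; no stereocentre is touched.

Step 14
Reactants: 21 7(A)-phenol pentabenzyl ether of the target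
Product: 22 epioritin-4α-ol-(6→6)-epioritin-4β-ol (target)
Conditions: H2 (1 atm), Pd(OH)2/C, THF–MeOH, rt; filtered under argon
Reagents that add atoms: none
Why: Neutral hydrogenolysis of the five aryl benzyl ethers, which should be much faster than cleavage of the secondary benzylic C4–OH or C2–O1 bonds; acid is avoided because C4 of either half epimerises through its para-hydroxybenzyl cation.

**Compound list**
1 | 2,3,4-trihydroxybenzaldehyde | O=Cc1ccc(O)c(O)c1O | starting material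
2 | 3-(benzyloxy)-2,4-dihydroxybenzaldehyde | O=Cc1ccc(O)c(OCc2ccccc2)c1O | intermediate
3 | 5,5′-bis(benzyloxy)-4,4′,6,6′-tetrahydroxybiphenyl-3,3′-dicarbaldehyde | O=Cc1cc(-c2cc(C=O)c(O)c(OCc3ccccc3)c2O)c(O)c(OCc2ccccc2)c1O | intermediate
4 | 5,5′-bis(benzyloxy)-4,4′,6′-trihydroxy-6-(tosyloxy)biphenyl-3,3′-dicarbaldehyde | O=Cc1cc(-c2cc(C=O)c(O)c(OCc3ccccc3)c2OS(=O)(=O)c2ccc(C)cc2)c(O)c(OCc2ccccc2)c1O | intermediate
5 | 5,5′,6′-tris(benzyloxy)-4,4′-dihydroxy-6-(tosyloxy)biphenyl-3,3′-dicarbaldehyde | O=Cc1cc(-c2cc(C=O)c(O)c(OCc3ccccc3)c2OS(=O)(=O)c2ccc(C)cc2)c(OCc2ccccc2)c(OCc2ccccc2)c1O | intermediate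
6 | 5,5′,6′-tris(benzyloxy)-4,4′-dihydroxy-6-(tosyloxy)-3,3′-divinylbiphenyl | C=Cc1cc(-c2cc(C=C)c(O)c(OCc3ccccc3)c2OS(=O)(=O)c2ccc(C)cc2)c(OCc2ccccc2)c(OCc2ccccc2)c1O | intermediate
7 | 4-(benzyloxy)benzaldehyde | O=Cc1ccc(OCc2ccccc2)cc1 | starting material
8 | ethyl (E)-3-[4-(benzyloxy)phenyl]prop-2-enoate | CCOC(=O)/C=C/c1ccc(OCc2ccccc2)cc1 | intermediate
9 | (E)-3-[4-(benzyloxy)phenyl]prop-2-en-1-ol | OC/C=C/c1ccc(OCc2ccccc2)cc1 | intermediate
10 | (E)-3-[4-(benzyloxy)phenyl]allyl methyl carbonate | COC(=O)OC/C=C/c1ccc(OCc2ccccc2)cc1 | intermediate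
11 | 4,4′-bis{[(1S)-1-(4-benzyloxyphenyl)prop-2-en-1-yl]oxy}-5,5′,6′-tris(benzyloxy)-6-(tosyloxy)-3,3′-divinylbiphenyl | C(c1ccccc1)Oc1ccc([C@H](C=C)Oc3c(C=C)cc(-c4cc(C=C)c(c(OCc6ccccc6)c4OCc4ccccc4)O[C@H](c4ccc(OCc6ccccc6)cc4)C=C)c(OS(=O)(=O)c4ccc(C)cc4)c3OCc3ccccc3)cc1 | intermediate
12 | (2S,2′S)-6,6′-bi(2H-chromene): each ring 2-(4-benzyloxyphenyl), 8-OBn; unit A 7-OTs; unit B 7-OBn | C(c1ccccc1)Oc1ccc([C@H]2Oc3c(cc(-c4cc5c(c(OCc6ccccc6)c4OCc4ccccc4)O[C@H](c4ccc(OCc6ccccc6)cc4)C=C5)c(OS(=O)(=O)c4ccc(C)cc4)c3OCc3ccccc3)C=C2)cc1 | intermediate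
13 | 12 with 3β-iodo and 4α-benzoyloxy on unit B | C(c1ccccc1)Oc1ccc([C@H]2Oc3c(cc(-c4cc5c(c(OCc6ccccc6)c4OCc4ccccc4)O[C@H](c4ccc(OCc6ccccc6)cc4)[C@@H](I)[C@@H]5OC(=O)c4ccccc4)c(OS(=O)(=O)c4ccc(C)cc4)c3OCc3ccccc3)C=C2)cc1 | intermediate
14 | 12 with an α-fused 2-phenyl-1,3-dioxolan-2-ylium ring across C3/C4 of unit B, benzoate salt | C(c1ccccc1)Oc1ccc([C@H]2Oc3c(cc(-c4cc5c(c(OCc6ccccc6)c4OCc4ccccc4)O[C@H](c4ccc(OCc6ccccc6)cc4)[C@H](O[C+](c4ccccc4)O6)[C@@H]56)c(OS(=O)(=O)c4ccc(C)cc4)c3OCc3ccccc3)C=C2)cc1.[O-]C(=O)c1ccccc1 | intermediate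
15 | unit B 3α,4β-bis(benzoyloxy)flavan (7,8,4′-tri-OBn) joined at C6 to the unit A (2S)-flav-3-ene (7-OTs, 8,4′-di-OBn) | C(c1ccccc1)Oc1ccc([C@H]2Oc3c(cc(-c4cc5c(c(OCc6ccccc6)c4OCc4ccccc4)O[C@H](c4ccc(OCc6ccccc6)cc4)[C@H](OC(=O)c4ccccc4)[C@H]5OC(=O)c4ccccc4)c(OS(=O)(=O)c4ccc(C)cc4)c3OCc3ccccc3)C=C2)cc1 | intermediate
16 | 15 with 3β-iodo and 4α-acetoxy on unit A | C(c1ccccc1)Oc1ccc([C@H]2Oc3c(cc(-c4cc5c(c(OCc6ccccc6)c4OCc4ccccc4)O[C@H](c4ccc(OCc6ccccc6)cc4)[C@H](OC(=O)c4ccccc4)[C@H]5OC(=O)c4ccccc4)c(OS(=O)(=O)c4ccc(C)cc4)c3OCc3ccccc3)[C@@H](OC(C)=O)[C@@H]2I)cc1 | intermediate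
17 | 15 with an α-fused 2-methyl-1,3-dioxolan-2-ylium ring across C3/C4 of unit A, acetate salt | C(c1ccccc1)Oc1ccc([C@H]2Oc3c(cc(-c4cc5c(c(OCc6ccccc6)c4OCc4ccccc4)O[C@H](c4ccc(OCc6ccccc6)cc4)[C@H](OC(=O)c4ccccc4)[C@H]5OC(=O)c4ccccc4)c(OS(=O)(=O)c4ccc(C)cc4)c3OCc3ccccc3)[C@@H](O[C+](C)O7)[C@H]27)cc1.CC(=O)[O-] | intermediate
18 | unit A 3α-acetoxy-4α-hydroxy (major hydroxy acetate), unit B 3α,4β-dibenzoate | C(c1ccccc1)Oc1ccc([C@H]2Oc3c(cc(-c4cc5c(c(OCc6ccccc6)c4OCc4ccccc4)O[C@H](c4ccc(OCc6ccccc6)cc4)[C@H](OC(=O)c4ccccc4)[C@H]5OC(=O)c4ccccc4)c(OS(=O)(=O)c4ccc(C)cc4)c3OCc3ccccc3)[C@@H](O)[C@H]2OC(C)=O)cc1 | intermediate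
19 | unit A 3α,4α-diacetate (7-OTs), unit B 3α,4β-dibenzoate, five benzyl ethers | C(c1ccccc1)Oc1ccc([C@H]2Oc3c(cc(-c4cc5c(c(OCc6ccccc6)c4OCc4ccccc4)O[C@H](c4ccc(OCc6ccccc6)cc4)[C@H](OC(=O)c4ccccc4)[C@H]5OC(=O)c4ccccc4)c(OS(=O)(=O)c4ccc(C)cc4)c3OCc3ccccc3)[C@@H](OC(C)=O)[C@H]2OC(C)=O)cc1 | intermediate
20 | tetraol tosylate: unit A 3α,4α-diol with 7-OTs, unit B 3α,4β-diol, five benzyl ethers | C(c1ccccc1)Oc1ccc([C@H]2Oc3c(cc(-c4cc5c(c(OCc6ccccc6)c4OCc4ccccc4)O[C@H](c4ccc(OCc6ccccc6)cc4)[C@H](O)[C@H]5O)c(OS(=O)(=O)c4ccc(C)cc4)c3OCc3ccccc3)[C@@H](O)[C@H]2O)cc1 | intermediate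
21 | target with benzyl ethers on O8(A), O4′(A), O7(B), O8(B), O4′(B) and free O7(A)–H | C(c1ccccc1)Oc1ccc([C@H]2Oc3c(cc(-c4cc5c(c(OCc6ccccc6)c4OCc4ccccc4)O[C@H](c4ccc(OCc6ccccc6)cc4)[C@H](O)[C@H]5O)c(O)c3OCc3ccccc3)[C@@H](O)[C@H]2O)cc1 | intermediate
22 | (2R,3R,4R)-flavan-3,4,7,8,4′-pentaol joined C6–C6 to (2R,3R,4S)-flavan-3,4,7,8,4′-pentaol | Oc1ccc([C@H]2Oc3c(cc(-c4cc5c(c(O)c4O)O[C@H](c4ccc(O)cc4)[C@H](O)[C@H]5O)c(O)c3O)[C@@H](O)[C@H]2O)cc1 | target

**Totals and risks**
Total step count: 14. Longest linear sequence: 11 steps (1–5, 9–14).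

Steps most likely to fail:

1. Step 11. When silver removes iodide from C3(B), migration of the electron-rich aryl carbon C4a(B) from C4 to C3 (ring contraction) can compete with benzoyloxy participation, and at the temperature of that stage residual hypoiodite can begin to add to unit A, eroding site selectivity. The fallback sets out from 12 and keeps the electronic gating but uses no silver and no heating: NBS (1.0 equiv) in THF–water at 0 °C should give the unit-B bromohydrin F1 (3β-Br, 4α-OH). K2CO3 in acetonitrile should close it to the unit-B 3α,4α-epoxide F2. Benzoic acid with caesium benzoate in toluene should open the epoxide at the benzylic C4(B) with inversion to the unit-B 3α-ol 4β-benzoate F3. Benzoyl chloride/pyridine then gives 15, where the route is rejoined.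

2. Step 12. The hot aqueous acetic acid stage can ionise the benzylic C4(B) benzoate of the half made first (assisted by the trans C3 benzoate), letting unit B drift toward the cis series, and excess acetyl hypoiodite can iodinate the benzyloxy-arene rings. The fallback sets out from 15 and avoids any aqueous acid: NBS in THF–water should give the unit-A bromohydrin F4 (3β-Br, 4α-OH). Boc2O/DMAP should convert it to the unit-A 4α-tert-butyl carbonate F5. AgOTf with 2,6-di-tert-butylpyridine in dry CH2Cl2 should let the carbonate carbonyl oxygen displace bromide at C3(A) with inversion and lose isobutene, giving the unit-A 3α,4α-cyclic carbonate F6. F6 enters step 13 in place of 19 (methoxide opens the cyclic carbonate along with the benzoates, giving 20), and the route is rejoined at 21.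

3. Step 9. Attack of the doubly ortho-substituted phenoxides on the electron-rich aryl-allyl iridium complex may be slow, with linear ether formation and re-ionisation of the branched ethers lowering the enantiomeric purity at C2. The fallback sets out from 5 and replaces steps 5, 9 and 10 by a benzopyrylium route: (ethoxycarbonylmethylene)triphenylphosphorane in N,N-diethylaniline at reflux should give the bis-coumarin F7. DIBAL-H at −78 °C should reduce it to the bis-lactol F8, and ethanol/PPTS should give the bis(2-ethoxy-2H-chromene) F9. A chiral tartaramide diol with a lanthanide triflate, known for enantioselective boronate addition to chromene acetals, should then add the aryl group of diethyl [4-(benzyloxy)phenyl]boronate F10 (from the commercial boronic acid and ethanol) to both 7,8-dioxygenated benzopyrylium ions. The catalyst enantiomer is chosen to give 2S, and the product is 12, where the route is rejoined.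

**Further compounds**
F1 | step 11 | unit-B bromohydrin of 12 (3β-Br, 4α-OH) | C(c1ccccc1)Oc1ccc([C@H]2Oc3c(cc(-c4cc5c(c(OCc6ccccc6)c4OCc4ccccc4)O[C@H](c4ccc(OCc6ccccc6)cc4)[C@@H](Br)[C@@H]5O)c(OS(=O)(=O)c4ccc(C)cc4)c3OCc3ccccc3)C=C2)cc1
F2 | step 11 | unit-B 3α,4α-epoxide of 12 | C(c1ccccc1)Oc1ccc([C@H]2Oc3c(cc(-c4cc5c(c(OCc6ccccc6)c4OCc4ccccc4)O[C@H](c4ccc(OCc6ccccc6)cc4)[C@H](O6)[C@@H]56)c(OS(=O)(=O)c4ccc(C)cc4)c3OCc3ccccc3)C=C2)cc1
F3 | step 11 | unit-B 3α-ol 4β-benzoate | C(c1ccccc1)Oc1ccc([C@H]2Oc3c(cc(-c4cc5c(c(OCc6ccccc6)c4OCc4ccccc4)O[C@H](c4ccc(OCc6ccccc6)cc4)[C@H](O)[C@H]5OC(=O)c4ccccc4)c(OS(=O)(=O)c4ccc(C)cc4)c3OCc3ccccc3)C=C2)cc1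
F4 | step 12 | unit-A bromohydrin of 15 (3β-Br, 4α-OH) | C(c1ccccc1)Oc1ccc([C@H]2Oc3c(cc(-c4cc5c(c(OCc6ccccc6)c4OCc4ccccc4)O[C@H](c4ccc(OCc6ccccc6)cc4)[C@H](OC(=O)c4ccccc4)[C@H]5OC(=O)c4ccccc4)c(OS(=O)(=O)c4ccc(C)cc4)c3OCc3ccccc3)[C@@H](O)[C@@H]2Br)cc1
F5 | step 12 | unit-A 3β-bromo 4α-tert-butyl carbonate | C(c1ccccc1)Oc1ccc([C@H]2Oc3c(cc(-c4cc5c(c(OCc6ccccc6)c4OCc4ccccc4)O[C@H](c4ccc(OCc6ccccc6)cc4)[C@H](OC(=O)c4ccccc4)[C@H]5OC(=O)c4ccccc4)c(OS(=O)(=O)c4ccc(C)cc4)c3OCc3ccccc3)[C@@H](OC(=O)OC(C)(C)C)[C@@H]2Br)cc1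
F6 | step 12 | unit-A 3α,4α-cyclic carbonate | C(c1ccccc1)Oc1ccc([C@H]2Oc3c(cc(-c4cc5c(c(OCc6ccccc6)c4OCc4ccccc4)O[C@H](c4ccc(OCc6ccccc6)cc4)[C@H](OC(=O)c4ccccc4)[C@H]5OC(=O)c4ccccc4)c(OS(=O)(=O)c4ccc(C)cc4)c3OCc3ccccc3)[C@@H](OC(=O)O7)[C@H]27)cc1
F7 | step 9 | 6,6′-bicoumarin, 8,8′,7′-tris(benzyloxy), 7-tosyloxy | O=C1Oc2c(C=C1)cc(-c1cc3C=CC(=O)Oc3c(OCc3ccccc3)c1OCc1ccccc1)c(OS(=O)(=O)c1ccc(C)cc1)c2OCc1ccccc1
F8 | step 9 | corresponding bis(2H-chromen-2-ol) | OC1Oc2c(C=C1)cc(-c1cc3C=CC(O)Oc3c(OCc3ccccc3)c1OCc1ccccc1)c(OS(=O)(=O)c1ccc(C)cc1)c2OCc1ccccc1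
F9 | step 9 | corresponding bis(2-ethoxy-2H-chromene) | CCOC1Oc2c(C=C1)cc(-c1cc3C=CC(OCC)Oc3c(OCc3ccccc3)c1OCc1ccccc1)c(OS(=O)(=O)c1ccc(C)cc1)c2OCc1ccccc1
F10 | step 9 | diethyl [4-(benzyloxy)phenyl]boronate | CCOB(OCC)c1ccc(OCc2ccccc2)cc1
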